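**Retrosynthetic overview** (eudesmane numbering C1–C15)
1. Presumed biosynthesis: farnesyl C6–C7 closure with loss of H13 gives a germacranolide, and the lactone forms from 8-OH and the C12 acid. C10, activated next to an oxygenated C1, then bonds to C5 to give a 1-hydroxyeudesm-5-en-12,8-olide. C1–C10 Grob scission follows, with oxygen arriving at C6.
2. Target ⇐ C1 aldehyde ⇐ oxidative Grob scission of 1-hydroxyeudesma-5,11(13)-dien-12,8-olide. The allyl intermediate is captured by isovalerate, which sets C6 and installs the ester in one step.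
3. That eudesmanolide ⇐ one radical cascade of an acyclic enyne. The C10 radical beside the C1 carbinol attacks C5 (ring A). The C6 vinyl radical then attacks C7 of the butenolide (ring B), and loss of acetate unveils the 11(13)-methylene.
4. Enyne ⇐ Nozaki–Hiyama–Kishi union (C1–C10) of (S)-4-methylhex-5-ynal with a 2-bromoallyl butenolide. C4 comes from (S)-citronellal and C8 from the asymmetric 2-bromoallylation of acrolein. O8 is acylated by the C12 acid and the lactone ring is then closed.
5. Ring order: lactone → ring A → ring B (same flask) → ring A opened.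

Assumption: the C1 and C10 centres of the two intermediates that carry them are taken on as epimer mixtures, because both centres are erased by the scission.

**Step 1**
Reactants: 1 (S)-citronellal
Product: 3 (S)-3,7-dimethyloct-6-en-1-yne, via enol nonaflate 2 (not isolated)
Conditions: n-C4F9SO2F (1.3 equiv), t-BuN=P(pyrrolidin-1-yl)3 (2.5 equiv), DMF, −20 °C to rt
Reagents that add atoms: none
Why: One-pot enol nonaflation and E2 elimination (aldehyde-to-alkyne dehydration) works because the metal-free, non-nucleophilic phosphazene base both forms and eliminates the alkenyl nonaflate, while the C4 centre is not touched and stays (S) and the trisubstituted olefin is inert.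

**Step 2**
Reactants: 3 (S)-3,7-dimethyloct-6-en-1-yne
Product: 5 (S)-4-methylhex-5-ynal, via ozonide 4 (not isolated)
Conditions: O3 (1.0 equiv, Sudan red end point), CH2Cl2, −78 °C; then Me2S, −78 °C to rt
Reagents that add atoms: ozone, [O-][O+]=O
Why: Ozonolysis is chemoselective because the electron-rich trisubstituted olefin reacts far faster with ozone than a terminal alkyne, and reductive work-up of the ozonide gives the C1 aldehyde without touching C4.

**Step 3**
Reactants: 6 2-(bromomethyl)acrylic acid
Product: 7 2-(acetoxymethyl)acrylic acid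
Conditions: NaOAc (1.5 equiv), AcOH, 70 °C
Reagents that add atoms: sodium acetate, CC(=O)[O-].[Na+]
Why: SN2 displacement of the activated allylic bromide by acetate installs a leaving group on C13 that tolerates chromium chemistry and later unveils the 11(13)-methylene.

**Step 4**
Reactants: 8 acrolein; 9 2,3-dibromopropene
Product: 11 (R)-5-bromohexa-1,5-dien-3-ol, via silyl ether 10 (not isolated)
Conditions: CrBr3 (10 mol %), chiral oxazoline–sulfonamide ligand (11 mol %, the enantiomer giving the R alcohol), Et3N (20 mol %), Co(phthalocyaninate) (1 mol %), Mn powder (2 equiv), Me3SiCl (1.5 equiv), THF, 0 °C; then 1 M HCl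
Reagents that add atoms: none
Why: In this catalytic asymmetric Nozaki–Hiyama 2-haloallylation, divalent chromium (regenerated by Mn) activates only the allylic C–Br bond, and the allylchromium adds 1,2 to acrolein through a ligand-controlled cyclic transition state that sets C8 as (R) while the vinylic bromide survives.

**Step 5**
Reactants: 7 2-(acetoxymethyl)acrylic acid; 11 (R)-5-bromohexa-1,5-dien-3-ol
Product: 13 (R)-5-bromohexa-1,5-dien-3-yl 2-(acetoxymethyl)acrylate, via acid chloride 12 (not isolated)
Conditions: (COCl)2, DMF (cat.), CH2Cl2, 0 °C; then 11, 2,6-lutidine, CH2Cl2, −20 to 0 °C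
Reagents that add atoms: none
Why: O-acylation through the acid chloride joins O8 to the C12 acyl carbon with retention at C8, and the hindered, weakly nucleophilic base avoids SN2′ attack on the allylic acetate.

**Step 6**
Reactants: 13 (R)-5-bromohexa-1,5-dien-3-yl 2-(acetoxymethyl)acrylate
Product: 14 [(5R)-5-(2-bromoprop-2-en-1-yl)-2-oxo-2,5-dihydrofuran-3-yl]methyl acetate
Conditions: second-generation Grubbs catalyst (5 mol %), CH2Cl2 (0.01 M), 40 °C
Reagents that add atoms: none
Why: Ring-closing metathesis of the vinyl group with the 2-substituted acrylate closes the butenolide (C7=C11), driven by loss of ethene, while the 2-bromoalkene is too hindered and deactivated to engage the ruthenium carbene.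

**Step 7**
Reactants: 14 the bromoallyl butenolide; 5 (S)-4-methylhex-5-ynal
Product: 15 [(5R)-5-[(6S)-3-hydroxy-6-methyl-2-methylideneoct-7-yn-1-yl]-2-oxo-2,5-dihydrofuran-3-yl]methyl acetate (C1 epimers)
Conditions: CrCl2 (4 equiv), NiCl2 (1 mol %), DMF, rt; aqueous work-up
Reagents that add atoms: none
Why: The Nozaki–Hiyama–Kishi coupling forms C1–C10 because the alkenylchromium adds only to aldehydes and leaves lactone, acetate and terminal alkyne alone, and the new C1 carbinol centre needs no control since it later becomes an aldehyde.

**Step 8**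
Reactants: 15 the acyclic enyne alcohol
Product: 16 (4S,7R,8R)-1-hydroxyeudesma-5,11(13)-dien-12,8-olide (C1/C10 epimers)
Conditions: Fe(acac)3 (0.5 equiv), PhSiH2(Oi-Pr) (1.5 equiv, syringe pump, 8 h), Na2HPO4, degassed EtOAc (0.002 M), 60 °C
Reagents that add atoms: none
Why: Proposed new method: hydrogen-atom transfer from an iron hydride to the 10(14)-methylene, the only electron-neutral 1,1-disubstituted olefin, gives the C10 tertiary radical beside the C1 carbinol, which is the radical counterpart of the cation from a 1(10)-epoxy- or 1-hydroxy-10(14)-ene germacranolide; it closes 6-exo-dig on C5 (ring A), the C6 vinyl radical closes 6-exo-trig on C7 of the butenolide (ring B) on the only face the C8–C9 tether can reach, which sets H7 cis to H8, and the C11 radical is reduced by divalent iron to an enolate that expels acetate to give the 11(13)-methylene; slow silane addition, an aprotic solvent and high dilution keep hydrogen donors and bimolecular Giese additions slower than the first closure, and the closest known reaction types are metal-hydride HAT-initiated radical polycyclisations, iron-catalysed hydroallylation of olefins with Baylis–Hillman acetates and vinyl-radical cyclisations onto enoates.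

**Step 9**
Reactants: 16 the 1-hydroxyeudesmadienolide; 17 isovaleric acid
Product: 20 (4S,6S,7R,8R)-6-(3-methylbutanoyloxy)-1-oxo-1,10-secoeudesma-5(10),11(13)-dien-12,8-olide, via hypoiodite 18 (not isolated), via allylic iodide 19 (not isolated)
Conditions: PhI(OAc)2 (1.3 equiv), 17 (4 equiv), PhCl, 40 °C, vacuum (AcOH removed); then 16, I2 (0.5 equiv), CH2Cl2, visible light, 0 °C to rt
Reagents that add atoms: isovaleric acid, CC(C)CC(=O)O, delivered as PhI(O2CCH2CHMe2)2, CC(C)CC(=O)OI(OC(=O)CC(C)C)c1ccccc1
Why: Proposed new method: under Suárez-type conditions the C1 hypoiodite homolyses, and the alkoxyl radical cleaves C1–C10 because this gives an aldehyde and a stabilised C10–C5–C6 allyl radical (oxidative Grob fragmentation); iodine transfer gives the allylic iodide, which ionises and is captured by isovalerate at the less hindered C6 terminus, leaving the tetrasubstituted 5(10)-olefin, from the α face opposite the cis-fused β-lactone, which sets C6 as (S); the closest known reaction is the lead tetraacetate or iodane/iodine fragmentation of 19-hydroxy-Δ5-steroids to 6-acetoxy-19-nor-5(10)-enes.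

**Step 10**
Reactants: 20 the seco aldehyde
Product: 21 target, 6-O-isovalerylbritannilactone (CNP0289409.1)
Conditions: NaBH(OAc)3 (1.5 equiv), 1,2-dichloroethane, rt
Reagents that add atoms: none
Why: Chemoselective hydride reduction works because the attenuated triacetoxyborohydride reduces only the unhindered aldehyde and leaves the α-methylene lactone, the allylic ester and all four stereocentres untouched.

**Compound list**
1 | (S)-citronellal | O=CC[C@@H](C)CCC=C(C)C | starting material
2 | (3S)-3,7-dimethylocta-1,6-dien-1-yl nonaflate (E/Z) | FC(F)(F)C(F)(F)C(F)(F)C(F)(F)S(=O)(=O)OC=C[C@@H](C)CCC=C(C)C | intermediate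
3 | (S)-3,7-dimethyloct-6-en-1-yne | C#C[C@@H](C)CCC=C(C)C | intermediate
4 | 3,3-dimethyl-5-[(3S)-3-methylpent-4-yn-1-yl]-1,2,4-trioxolane | C#C[C@@H](C)CCC1OOC(C)(C)O1 | intermediate
5 | (S)-4-methylhex-5-ynal | C#C[C@@H](C)CCC=O | intermediate
6 | 2-(bromomethyl)acrylic acid | C=C(CBr)C(=O)O | starting material
7 | 2-(acetoxymethyl)acrylic acid | C=C(COC(C)=O)C(=O)O | intermediate
8 | acrolein | C=CC=O | starting material
9 | 2,3-dibromopropene | C=C(Br)CBr | starting material
10 | (R)-5-bromohexa-1,5-dien-3-yl trimethylsilyl ether | C[Si](C)(C)O[C@@H](C=C)CC(Br)=C | intermediate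
11 | (R)-5-bromohexa-1,5-dien-3-ol | O[C@@H](C=C)CC(Br)=C | intermediate
12 | 2-(acetoxymethyl)acryloyl chloride | C=C(COC(C)=O)C(=O)Cl | intermediate
13 | (R)-5-bromohexa-1,5-dien-3-yl 2-(acetoxymethyl)acrylate | C=C(COC(C)=O)C(=O)O[C@@H](C=C)CC(Br)=C | intermediate
14 | [(5R)-5-(2-bromoprop-2-en-1-yl)-2-oxo-2,5-dihydrofuran-3-yl]methyl acetate | O=C1O[C@H](CC(Br)=C)C=C1COC(C)=O | intermediate
15 | [(5R)-5-[(6S)-3-hydroxy-6-methyl-2-methylideneoct-7-yn-1-yl]-2-oxo-2,5-dihydrofuran-3-yl]methyl acetate (C1 epimers) | C#C[C@@H](C)CCC(O)C(=C)C[C@H]1OC(=O)C(COC(C)=O)=C1 | intermediate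
16 | (4S,7R,8R)-1-hydroxyeudesma-5,11(13)-dien-12,8-olide (C1/C10 epimers) | C=C1C(=O)O[C@@H]2CC3(C)C(O)CC[C@H](C)C3=C[C@H]12 | intermediate
17 | isovaleric acid | CC(C)CC(=O)O | starting material
18 | C1 hypoiodite of 16 | C=C1C(=O)O[C@@H]2CC3(C)C(OI)CC[C@H](C)C3=C[C@H]12 | intermediate
19 | 6-iodo-1-oxo-1,10-secoeudesma-5(10),11(13)-dien-12,8-olide (C6 epimers) | C=C1C(=O)O[C@@H]2CC(C)=C([C@@H](C)CCC=O)C(I)[C@H]12 | intermediate
20 | (4S,6S,7R,8R)-6-(3-methylbutanoyloxy)-1-oxo-1,10-secoeudesma-5(10),11(13)-dien-12,8-olide | C=C1C(=O)O[C@@H]2CC(C)=C([C@@H](C)CCC=O)[C@@H](OC(=O)CC(C)C)[C@H]12 | intermediate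
21 | 6-O-isovalerylbritannilactone (CNP0289409.1) | C=C1C(=O)O[C@@H]2CC(C)=C([C@@H](C)CCCO)[C@@H](OC(=O)CC(C)C)[C@H]12 | target

**Total step count:** 10. **Longest linear sequence:** 7 (steps 4, 5, 6, 7, 8, 9, 10).

**Steps most likely to fail**

Step 8. The first 6-exo-dig closure of a hindered nucleophilic radical is slow. The radical can be reduced early or trapped by the α-methylene lactone already formed, and the vinyl radical can abstract H8. The fallback sets out from 15 and replaces the hydride-based initiation with the biosynthetic epoxide trigger. Reductive 1,3-transposition of the allylic alcohol (2-nitrobenzenesulfonylhydrazide, PPh3, diethyl azodicarboxylate, then warming) gives the 1(10)-trisubstituted olefin F1. mCPBA then oxidises only this olefin to the 1(10)-epoxide F2. Cp2TiCl, made from Cp2TiCl2 and Mn in THF, opens F2 to a long-lived β-titanoxy C10 radical with no hydride donor present. The same two closures follow, and the trivalent-titanium-derived enolate expels acetate. The route is rejoined at 16.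

Step 9. Capture of the allyl intermediate may occur at C10 or from the wrong face, and the alkoxyl radical may react along other paths. The fallback sets out from 16 and follows the ionic biosynthetic sequence. mCPBA epoxidises the 5(6)-olefin from the α face to give the 5α,6α-epoxide F3. BF3·OEt2 at −78 °C ionises C5–O and triggers the heterolytic Grob scission to the 6α-hydroxy seco aldehyde F4. Isovaleric anhydride with 4-dimethylaminopyridine acylates O6, and the route is rejoined at 20.

Step 4. Acrolein is an untested and polymerisable partner for the catalytic asymmetric haloallylation, so the enantiomeric excess may be poor. The fallback sets out from 8 and 9 and obtains the stereocentre by resolution instead of asymmetric addition. An indium-mediated Barbier reaction in aqueous THF gives the racemic alcohol F5. Sharpless kinetic resolution (Ti(Oi-Pr)4, L-(+)-diisopropyl tartrate, t-BuOOH 0.6 equiv, −20 °C) converts the fast-reacting (S)-enantiomer into the epoxy alcohol F6 and leaves the (R)-alcohol. The route is rejoined at 11.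

**Further compounds**
F1 | step 8 | [(5R)-5-[(6S)-2,6-dimethyloct-2-en-7-yn-1-yl]-2-oxo-2,5-dihydrofuran-3-yl]methyl acetate (E/Z) | C#C[C@@H](C)CCC=C(C)C[C@H]1OC(=O)C(COC(C)=O)=C1
F2 | step 8 | 1(10)-epoxide of F1 (epoxide diastereomers) | C#C[C@@H](C)CCC1OC1(C)C[C@H]2OC(=O)C(COC(C)=O)=C2
F3 | step 9 | 5α,6α-epoxy-1-hydroxyeudesm-11(13)-en-12,8-olide (C1/C10 epimers) | C=C1C(=O)O[C@@H]2CC3(C)C(O)CC[C@H](C)[C@@]34O[C@H]4[C@H]12
F4 | step 9 | (4S,6S,7S,8R)-6-hydroxy-1-oxo-1,10-secoeudesma-5(10),11(13)-dien-12,8-olide | C=C1C(=O)O[C@@H]2CC(C)=C([C@@H](C)CCC=O)[C@@H](O)[C@H]12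
F5 | step 4 | rac-5-bromohexa-1,5-dien-3-ol | OC(C=C)CC(Br)=C
F6 | step 4 | (1S)-3-bromo-1-[(2S)-oxiran-2-yl]but-3-en-1-ol | O[C@@H](CC(Br)=C)[C@@H]1CO1
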